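## Overview

- **Cuts.** The CH2CO2H arm on C3 is traced back to a C3-ethynyl group. The side chain is cut at C4′–C5′ (a Wittig alkene, saturated later). The C5–C1′ bond is cut to a dioxolanyl cation and the silyl dienol ether of prenal. The ring is opened at O2–C3 (hydroperoxide plus epoxide) and at C5 (ozonolysis of a methallyl group in methanol).
- **Enabling feature.** In the 1,2-dioxolane, C5 (bonded to O1, CH3, C4 and C1′) is at the ketone oxidation level, so it can become a planar peroxycarbenium carbon. Its chain begins C1′H2–C2′H(CH3)–C3′H2–C4′, which is prenal joined through a γ-carbon. C3 bears CH3 next to an acid arm that can travel as a C≡CH rod slimmer than CH3, so the two ring faces differ in size.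
- **Forward order.** The dioxolane is closed first, then C5–C1′ is made and the enal C=C is reduced. The phenylhexyl unit (benzene ring bought) is added by Wittig reaction, the alkyne becomes CH2CO2H, and the alkene is saturated last with diimide.
- **Stereochemistry.** C3 comes from (S)-2-methylglycidyl tosylate: it is retained in the epoxide transposition and inverted once at ring closure. C5 is set by 1,3-induction from C3 in the key step. C2′ is set by the chiral imidazolidinone catalyst of the transfer hydrogenation.

Key step: step 8

Assumption: the ring is numbered O1, O2, C3 (acid arm or its precursor), C4, C5 (side chain or OMe) and the chain C1′ to C10′ outward from the ring; the purchased tosylate is taken as enantiopure, and the ketal carbon C5 of every methoxy compound is an inconsequential mixture of epimers.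

## Route

**Step 1**
Reactants: 1 (S)-2-methylglycidyl tosylate; 2 isopropenylmagnesium bromide
Product: 3 (S)-2-hydroxy-2,4-dimethylpent-4-en-1-yl 4-methylbenzenesulfonate
Conditions: CuI (10 mol %), THF, −40 to −20 °C; then aq NH4Cl
Reagents that add atoms: none
Why: Copper-catalysed Grignard opening of a glycidyl sulfonate, in which the alkenylcopper species attacks the unhindered epoxide CH2 rather than the neopentyl-type CH2OTs, and no bond to the quaternary carbon is touched, so its configuration is carried over.

**Step 2**
Reactants: 3 (S)-2-hydroxy-2,4-dimethylpent-4-en-1-yl 4-methylbenzenesulfonate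
Product: 4 (S)-2-methyl-2-(2-methylallyl)oxirane
Conditions: K2CO3, MeOH, 0 °C to rt; extraction into CH2Cl2 (volatile, kept in solution)
Reagents that add atoms: none
Why: Intramolecular Williamson closure (3-exo-tet) of the tertiary alkoxide onto the primary tosylate carbon transposes the epoxide, and the quaternary centre is again only a spectator.

**Step 3**
Reactants: 4 (S)-2-methyl-2-(2-methylallyl)oxirane
Product: 5 (S)-2-(2-hydroperoxy-2-methoxypropyl)-2-methyloxirane (both ketal epimers)
Conditions: O3, CH2Cl2/MeOH, −78 °C; N2 purge, cold concentration, no reductive work-up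
Reagents that add atoms: ozone, [O-][O+]=O; methanol, CO
Why: Criegee ozonolysis in a participating solvent, in which the primary ozonide of a 1,1-disubstituted alkene splits into formaldehyde and the more substituted carbonyl oxide, methanol traps the latter as the α-methoxy hydroperoxide, and the epoxide is inert to ozone.

**Step 4**
Reactants: 5 (S)-2-(2-hydroperoxy-2-methoxypropyl)-2-methyloxirane
Product: 6 [(3R)-5-methoxy-3,5-dimethyl-1,2-dioxolan-3-yl]methanol (both C5 anomers)
Conditions: camphorsulfonic acid (5 mol %), CH2Cl2 with a few % MeOH, 0 °C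
Reagents that add atoms: none
Why: Acid-catalysed intramolecular epoxide opening by a hydroperoxide, in which the 5-exo-tet geometry and the electronic bias of a protonated 2,2-disubstituted epoxide both direct the OOH group to the quaternary carbon, backside attack inverts it to (3R), and the added methanol keeps C5 as the methyl ketal.

**Step 5**
Reactants: 6 [(3R)-5-methoxy-3,5-dimethyl-1,2-dioxolan-3-yl]methanol
Product: 7 (3R)-5-methoxy-3,5-dimethyl-1,2-dioxolane-3-carbaldehyde
Conditions: Dess–Martin periodinane, pyridine, CH2Cl2, 0 °C to rt
Reagents that add atoms: none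
Why: Dess–Martin oxidation is neutral and does not reduce O–O bonds, and because C3 has no hydrogen neither epimerisation nor Kornblum–DeLaMare cleavage can occur.

**Step 6**
Reactants: 7 (3R)-5-methoxy-3,5-dimethyl-1,2-dioxolane-3-carbaldehyde
Product: 8 (3R)-3-ethynyl-5-methoxy-3,5-dimethyl-1,2-dioxolane (both C5 anomers)
Conditions: dimethyl (1-diazo-2-oxopropyl)phosphonate, K2CO3, MeOH, 0 °C
Reagents that add atoms: dimethyl (1-diazo-2-oxopropyl)phosphonate, COP(=O)(OC)C(=[N+]=[N-])C(C)=O
Why: Seyferth–Gilbert homologation under Ohira–Bestmann conditions, in which the diazophosphonate anion released in situ olefinates the non-enolisable aldehyde, loss of N2 and a 1,2-hydrogen shift give the terminal alkyne, the weak base and low temperature restrain fragmentation of the α-peroxy aldehyde, and C3 is untouched.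

**Step 7**
Reactants: 9 3-methylbut-2-enal
Product: 10 (E)-3-methyl-1-(trimethylsilyloxy)buta-1,3-diene
Conditions: TMSOTf, Et3N, Et2O, 0 °C to rt; pentane extraction, distillation
Reagents that add atoms: trimethylsilyl trifluoromethanesulfonate, C[Si](C)(C)OS(=O)(=O)C(F)(F)F
Why: Soft enolisation, in which O-silylation of the enal followed by γ-deprotonation by the amine gives the linear silyl dienol ether, and the preferred s-trans enal leads to the E enol ether.

**Step 8**
Reactants: 8 (3R)-3-ethynyl-5-methoxy-3,5-dimethyl-1,2-dioxolane; 10 (E)-3-methyl-1-(trimethylsilyloxy)buta-1,3-diene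
Product: 12 (E/Z)-4-[(3R,5R)-5-ethynyl-3,5-dimethyl-1,2-dioxolan-3-yl]-3-methylbut-2-enal, via dioxolanylium ion 11 (not isolated)
Conditions: TiCl4 (1.0 equiv) added to 8 and 10 (2 equiv), CH2Cl2, −78 °C; quench at −78 °C with aq NaHCO3
Reagents that add atoms: none
Why: Proposed new method: TiCl4 abstracts the C5 methoxy group from either anomer of 8, so both collapse to the same planar 1,2-dioxolan-3-ylium (peroxycarbenium) ion 11, which is captured at C5 by the terminal CH2 of 10; loss of the silyl group then unveils the β-methyl enal, the only bond formed being C5–C1′ and no ring being closed. The closest known reaction types are the Lewis acid substitution of 3-alkoxy-1,2-dioxolanes by silyl enol ethers, silyl ketene acetals and allylsilanes, and the vinylogous Mukaiyama reaction of silyl dienol ethers with acetals; what is new is their combination on a peroxycarbenium ion. The new quaternary centre C5 is controlled by C3: in the ion C4, C5, O1 and O2 are coplanar and C3 is the envelope flap, its methyl sits pseudoequatorial and the much slimmer ethynyl rod pseudoaxial, and the staggered inside trajectory brings the nucleophile in on the ethynyl face, anti to the C3 methyl, which should give the (3R,5R) isomer with the two ring methyls cis. The γ-regioselectivity that is needed should follow from a fully substituted cation meeting the unhindered terminal carbon of the diene rather than its more crowded α-carbon. Chemoselectivity rests on the ketal carbon being the only readily ionised site, on C3 carrying no hydrogen and on the inertness of a terminal alkyne to TiCl4 at −78 °C, and the enal geometry is irrelevant because the next step is geometry-convergent.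

**Step 9**
Reactants: 12 (E/Z)-4-[(3R,5R)-5-ethynyl-3,5-dimethyl-1,2-dioxolan-3-yl]-3-methylbut-2-enal
Product: 13 (3S)-4-[(3R,5R)-5-ethynyl-3,5-dimethyl-1,2-dioxolan-3-yl]-3-methylbutanal
Conditions: (S)-2-tert-butyl-3-methylimidazolidin-4-one·Cl3CCO2H (20 mol %), Hantzsch ester (diethyl 2,6-dimethyl-1,4-dihydropyridine-3,5-dicarboxylate, 1.2 equiv), CHCl3, −30 °C
Reagents that add atoms: none
Why: Iminium-catalysed transfer hydrogenation, in which the E and Z iminium ions interconvert through the dienamine and the E ion reacts faster, its chain lies away from the tert-butyl group, hydride enters the β-carbon on the face opposite that group, which for the (S)-catalyst sets the (S) centre at C2′ (renamed R in the target only through a priority change), and neither O–O bond nor alkyne is touched.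

**Step 10**
Reactants: 14 (6-bromohexyl)benzene
Product: 15 (6-phenylhexyl)triphenylphosphonium bromide
Conditions: PPh3, MeCN, reflux; precipitation from Et2O to remove free phosphine
Reagents that add atoms: triphenylphosphine, c1ccc(cc1)P(c1ccccc1)c1ccccc1
Why: SN2 quaternisation of triphenylphosphine by an unhindered primary bromide.

**Step 11**
Reactants: 13 (3S)-4-[(3R,5R)-5-ethynyl-3,5-dimethyl-1,2-dioxolan-3-yl]-3-methylbutanal; 15 (6-phenylhexyl)triphenylphosphonium bromide
Product: 17 (3R,5R)-3-ethynyl-3,5-dimethyl-5-[(2R,4Z)-2-methyl-10-phenyldec-4-en-1-yl]-1,2-dioxolane, via phosphonium ylide 16 (not isolated)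
Conditions: 15 (1.3 equiv), NaHMDS (1.2 equiv), THF, 0 °C; then 13, −78 °C to rt
Reagents that add atoms: none
Why: Lithium-free Wittig olefination with a non-stabilised ylide (kinetic cis-oxaphosphetane, hence Z, although the geometry does not matter), in which the ylide is too weak a base to deprotonate the alkyne, no free phosphine is present to attack the O–O bond, and the stereocentre β to the aldehyde cannot epimerise.

**Step 12**
Reactants: 17 (3R,5R)-3-ethynyl-3,5-dimethyl-5-[(2R,4Z)-2-methyl-10-phenyldec-4-en-1-yl]-1,2-dioxolane
Product: 19 2-{(3R,5R)-3,5-dimethyl-5-[(2R,4Z)-2-methyl-10-phenyldec-4-en-1-yl]-1,2-dioxolan-3-yl}acetaldehyde, via E-alkenylborane 18 (not isolated)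
Conditions: Cy2BH (1.05 equiv, from BH3·THF and cyclohexene), THF, 0 °C; then 30 % H2O2, pH 7–8 phosphate buffer, 0 °C
Reagents that add atoms: hydrogen peroxide, OO (the aldehyde oxygen); dicyclohexylborane, B(C1CCCCC1)C1CCCCC1 (boron and cyclohexyl groups stay only in 18)
Why: Hydroboration–oxidation of a terminal alkyne, in which the hindered dialkylborane adds syn and anti-Markovnikov to the alkyne far faster than to an internal Z-alkene and stops after one addition, and the buffered oxidation releases the enol and hence the aldehyde without base-induced β-elimination of the peroxide.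

**Step 13**
Reactants: 19 2-{(3R,5R)-3,5-dimethyl-5-[(2R,4Z)-2-methyl-10-phenyldec-4-en-1-yl]-1,2-dioxolan-3-yl}acetaldehyde
Product: 20 2-{(3R,5R)-3,5-dimethyl-5-[(2R,4Z)-2-methyl-10-phenyldec-4-en-1-yl]-1,2-dioxolan-3-yl}acetic acid
Conditions: NaClO2, NaH2PO4, 2-methyl-2-butene (excess), t-BuOH/H2O, 0 °C to rt
Reagents that add atoms: sodium chlorite, [Na+].[O-]Cl=O
Why: Pinnick oxidation at mildly acidic pH converts the aldehyde into the acid without enolate chemistry at the β-peroxy position, and the sacrificial alkene removes hypochlorous acid before it can reach the Z-alkene.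

**Step 14**
Reactants: 20 2-{(3R,5R)-3,5-dimethyl-5-[(2R,4Z)-2-methyl-10-phenyldec-4-en-1-yl]-1,2-dioxolan-3-yl}acetic acid
Product: 21 2-{(3R,5R)-3,5-dimethyl-5-[(2R)-2-methyl-10-phenyldecyl]-1,2-dioxolan-3-yl}acetic acid (CNP0311791.1)
Conditions: KO2CN=NCO2K (excess, in portions), AcOH, MeOH/CH2Cl2, 0 °C to rt
Reagents that add atoms: none
Why: Diimide reduction transfers two hydrogens concertedly to the C=C bond and, unlike catalytic hydrogenation, leaves the O–O bond, the arene and all three stereocentres untouched.

## Compound list

1 | (S)-2-methylglycidyl tosylate | Cc1ccc(cc1)S(=O)(=O)OC[C@]1(C)CO1 | starting material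
2 | isopropenylmagnesium bromide | C=C(C)[Mg]Br | starting material
3 | (S)-2-hydroxy-2,4-dimethylpent-4-en-1-yl 4-methylbenzenesulfonate | Cc1ccc(cc1)S(=O)(=O)OC[C@](O)(C)CC(C)=C | intermediate
4 | (S)-2-methyl-2-(2-methylallyl)oxirane | C=C(C)C[C@@]1(C)CO1 | intermediate
5 | (S)-2-(2-hydroperoxy-2-methoxypropyl)-2-methyloxirane, both ketal epimers | COC(C)(OO)C[C@@]1(C)CO1 | intermediate
6 | [(3R)-5-methoxy-3,5-dimethyl-1,2-dioxolan-3-yl]methanol, both C5 anomers | COC1(C)C[C@](C)(CO)OO1 | intermediate
7 | (3R)-5-methoxy-3,5-dimethyl-1,2-dioxolane-3-carbaldehyde, both C5 anomers | COC1(C)C[C@](C)(C=O)OO1 | intermediate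
8 | (3R)-3-ethynyl-5-methoxy-3,5-dimethyl-1,2-dioxolane, both C5 anomers | COC1(C)C[C@](C)(C#C)OO1 | intermediate
9 | 3-methylbut-2-enal | CC(C)=CC=O | starting material
10 | (E)-3-methyl-1-(trimethylsilyloxy)buta-1,3-diene | C=C(C)/C=C/O[Si](C)(C)C | intermediate
11 | (5R)-5-ethynyl-3,5-dimethyl-1,2-dioxolan-3-ylium ion (peroxycarbenium ion, not isolated) | C[C+]1C[C@](C)(C#C)OO1 | intermediate
12 | (E/Z)-4-[(3R,5R)-5-ethynyl-3,5-dimethyl-1,2-dioxolan-3-yl]-3-methylbut-2-enal | O=CC=C(C)C[C@]1(C)C[C@](C)(C#C)OO1 | intermediate
13 | (3S)-4-[(3R,5R)-5-ethynyl-3,5-dimethyl-1,2-dioxolan-3-yl]-3-methylbutanal | O=CC[C@@H](C)C[C@]1(C)C[C@](C)(C#C)OO1 | intermediate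
14 | (6-bromohexyl)benzene | BrCCCCCCc1ccccc1 | starting material
15 | (6-phenylhexyl)triphenylphosphonium bromide | [Br-].c1ccccc1CCCCCC[P+](c1ccccc1)(c1ccccc1)c1ccccc1 | intermediate
16 | (6-phenylhexylidene)triphenylphosphorane (not isolated) | c1ccccc1CCCCCC=P(c1ccccc1)(c1ccccc1)c1ccccc1 | intermediate
17 | (3R,5R)-3-ethynyl-3,5-dimethyl-5-[(2R,4Z)-2-methyl-10-phenyldec-4-en-1-yl]-1,2-dioxolane | c1ccccc1CCCCC/C=C\C[C@@H](C)C[C@]1(C)C[C@](C)(C#C)OO1 | intermediate
18 | (E)-alkenyl(dicyclohexyl)borane from 17 (not isolated) | c1ccccc1CCCCC/C=C\C[C@@H](C)C[C@]1(C)C[C@](C)(/C=C/B(C2CCCCC2)C2CCCCC2)OO1 | intermediate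
19 | 2-{(3R,5R)-3,5-dimethyl-5-[(2R,4Z)-2-methyl-10-phenyldec-4-en-1-yl]-1,2-dioxolan-3-yl}acetaldehyde | c1ccccc1CCCCC/C=C\C[C@@H](C)C[C@]1(C)C[C@](C)(CC=O)OO1 | intermediate
20 | 2-{(3R,5R)-3,5-dimethyl-5-[(2R,4Z)-2-methyl-10-phenyldec-4-en-1-yl]-1,2-dioxolan-3-yl}acetic acid | c1ccccc1CCCCC/C=C\C[C@@H](C)C[C@]1(C)C[C@](C)(CC(=O)O)OO1 | intermediate
21 | 2-{(3R,5R)-3,5-dimethyl-5-[(2R)-2-methyl-10-phenyldecyl]-1,2-dioxolan-3-yl}acetic acid (CNP0311791.1) | C[C@H](CCCCCCCCc1ccccc1)C[C@]1(C)C[C@](C)(CC(=O)O)OO1 | target

## Step count

Total step count: 14. Longest linear sequence: 12 steps (steps 1–6, 8, 9, 11–14, from 1 to 21).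

## Steps most likely to fail

**Step 8 (Proposed new method).**
- What may go wrong: the planar ion may show too little facial discrimination. The dienol ether may react through its α-carbon or oligomerise. The Lewis acid may expel the peroxide from the freshly formed enal.
- Fallback (known chemistry only): it sets out from 8. The established TiCl4-mediated substitution of 3-alkoxy-1,2-dioxolanes by a simple silyl enol ether, here 2-(trimethylsilyloxy)propene in CH2Cl2 at −78 °C, should give 1-[(3S,5R)-5-ethynyl-3,5-dimethyl-1,2-dioxolan-3-yl]propan-2-one F1, whose C5 epimers are separated by chromatography.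
- Horner–Wadsworth–Emmons olefination with the preformed sodium salt of diethyl cyanomethylphosphonate (THF, 0 °C) then leads to (E/Z)-4-[(3R,5R)-5-ethynyl-3,5-dimethyl-1,2-dioxolan-3-yl]-3-methylbut-2-enenitrile F2.
- DIBAL-H reduction at −78 °C with mild acidic hydrolysis of the imine returns to the route at 12.

**Step 9.**
- What may go wrong: the dienamine that makes the reaction geometry-convergent can push out the δ-peroxy group (vinylogous β-elimination with ring opening). The catalyst may also distinguish CH3 from CH2R only moderately.
- Fallback: it sets out from the chromatographically separated E isomer of 12 and replaces amine catalysis by biocatalysis. An ene-reductase of the Old Yellow Enzyme family, chosen from a panel for the required sense, is used with NADP+, glucose and glucose dehydrogenase in pH 7 buffer with a cosolvent.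
- The enzyme delivers hydride from the flavin to the β-carbon of the free enal without any dienamine, and the route is rejoined at 13. This makes no compound outside the list, F0.

**Step 6.**
- What may go wrong: methoxide or the phosphonate anion adds to the α-peroxy aldehyde, and the resulting alkoxide undergoes Grob-type C–C/O–O fragmentation faster than the olefination proceeds.
- Fallback: it sets out from 7 and avoids a free alkoxide. Wittig bromomethylenation with Ph3P=CHBr (from (bromomethyl)triphenylphosphonium bromide and KOt-Bu, THF, −78 °C) proceeds through an oxaphosphetane to (3R)-3-[(Z)-2-bromoethenyl]-5-methoxy-3,5-dimethyl-1,2-dioxolane F3.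
- Anti dehydrobromination of F3 with further KOt-Bu, a base that dialkyl peroxides without α-hydrogen tolerate, returns to the route at 8.

## Further compounds

F1 | step 8 | 1-[(3S,5R)-5-ethynyl-3,5-dimethyl-1,2-dioxolan-3-yl]propan-2-one | CC(=O)C[C@]1(C)C[C@](C)(C#C)OO1
F2 | step 8 | (E/Z)-4-[(3R,5R)-5-ethynyl-3,5-dimethyl-1,2-dioxolan-3-yl]-3-methylbut-2-enenitrile | N#CC=C(C)C[C@]1(C)C[C@](C)(C#C)OO1
F0 | step 9 | none | none
F3 | step 6 | (3R)-3-[(Z)-2-bromoethenyl]-5-methoxy-3,5-dimethyl-1,2-dioxolane | COC1(C)C[C@](C)(/C=C\Br)OO1
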